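**Plan**

- Labels: quinolone A is fused to the gem-dimethyl pyran A, quinolone B to pyran B. The cyclohexene is Ca(–C3 of A)=CbH–Cc(Me)(O–B)–CdH2–CeH(–C3 of B)–CfH(–CMe2–O–A).
- Enabling feature: pyran A (O–C4=C3–Ca–Cf–CMe2) with the Ca=Cb alkene exocyclic to it is the oxa-[4+2] adduct of an allenic quinone methide O=C4–C3=Ca=Cb of quinolone A and a Cf=CMe2 alkene. The retrosynthesis cuts Ca–Cf and O–CMe2 first, leaving an alkyne on Cc and an isobutenyl group on Ce, cis on pyran B.
- Further cuts: C3(A)–Ca (Sonogashira); then in pyran B Cc–CH3 (AlMe3 on an alkynyl ketal), Cb–Cc (acetylide to an aldehyde) and Ce–C3(B)/O–Cc (Michael addition–hemiacetalisation). Both halves come from one 4-hydroxyquinolone.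
- Forward order: quinolone ring, then pyran B, then the alkyne link to iodinated quinolone A, then cyclohexene and pyran A together in the last step.
- Stereochemistry: Ce from iminium catalysis with the (R)-silyl prolinol. Cc from Ce, because methyl is delivered last and trans to the isobutenyl group (an alkynyl nucleophile added last would end up trans to it, the wrong epimer). Cf in the cycloaddition from the cis tether and allylic 1,3-strain.

Key step: step 13

Assumption: the E-iminium ion of the diphenylprolinol silyl ether is attacked on the face remote from the CPh2OSiMe3 group, which for the (R)-catalyst gives the R centre at Ce; 4-hydroxy-2-quinolone tautomers are drawn throughout.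

**Route**

Step 1
Reactants: 1 2,3-dimethoxyaniline
Product: 3 2,3-dimethoxy-N-methylaniline, via hemiaminal ether 2 (not isolated)
Conditions: (CH2O)n, NaOMe, MeOH, reflux; then NaBH4, reflux
Reagents that add atoms: paraformaldehyde (as formaldehyde), C=O
Why: Reductive mono-N-methylation: methoxide-mediated condensation with formaldehyde stops at the N-methoxymethyl aniline, which NaBH4 reduces through the N-aryl imine, so that dimethylation is avoided.

Step 2
Reactants: 3 2,3-dimethoxy-N-methylaniline; 4 diethyl malonate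
Product: 6 4-hydroxy-7,8-dimethoxy-1-methylquinolin-2(1H)-one, via malonamate ester 5 (not isolated)
Conditions: Ph2O, 250 °C, EtOH distilled off, 1:1 stoichiometry
Reagents that add atoms: none
Why: Thermal malonate condensation (N-acylation, then intramolecular Friedel–Crafts-type acylation at the only free ortho position, para to a methoxy group) is the standard entry to 1-alkyl-4-hydroxy-2-quinolones.

Step 3
Reactants: 7 3-methylbut-2-enal; 8 (triphenylphosphoranylidene)acetaldehyde
Product: 9 (2E)-5-methylhexa-2,4-dienal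
Conditions: PhMe, 80 °C, slight excess of 7
Reagents that add atoms: none
Why: Wittig olefination with the stabilised formyl ylide should give the E-enal, the excess of 7 limiting a second homologation.

Step 4
Reactants: 6 4-hydroxy-7,8-dimethoxy-1-methylquinolin-2(1H)-one; 9 (2E)-5-methylhexa-2,4-dienal
Product: 11 (4R)-2-hydroxy-7,8-dimethoxy-6-methyl-4-(2-methylprop-1-en-1-yl)-2,3,4,6-tetrahydro-5H-pyrano[3,2-c]quinolin-5-one (anomer mixture), via open-chain aldehyde 10 (not isolated)
Conditions: (R)-2-[diphenyl(trimethylsilyloxy)methyl]pyrrolidine (20 mol %), PhCO2H (20 mol %), CH2Cl2, rt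
Reagents that add atoms: none
Why: Iminium-catalysed Michael addition–hemiacetalisation, established for 4-hydroxycoumarins and 4-hydroxyquinolinones with enals; C3 of 6 should attack the β-carbon (the δ-carbon is blocked by the gem-dimethyl group) on the iminium face remote from CPh2OSiMe3, setting Ce as R.

Step 5
Reactants: 11 the (4R)-lactol; 12 ethynyltrimethylsilane
Product: 13 4-hydroxy-3-[(4R,6RS)-6-hydroxy-2-methyl-8-(trimethylsilyl)oct-2-en-7-yn-4-yl]-7,8-dimethoxy-1-methylquinolin-2(1H)-one
Conditions: 12 (3.5 equiv), n-BuLi (3.3 equiv), THF, −78 °C; add 11, −78 → −20 °C; sat. aq. NH4Cl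
Reagents that add atoms: none
Why: Base opens the lactol to the aldehyde (the quinolonate is the leaving alkoxide) and the lithium acetylide adds 1,2 at low temperature, where retro-Michael loss of Ce is not expected; the carbinol configuration is irrelevant because it is oxidised next.

Step 6
Reactants: 13 the propargylic alcohol
Product: 16 (4R)-2,7,8-trimethoxy-6-methyl-4-(2-methylprop-1-en-1-yl)-2-[(trimethylsilyl)ethynyl]-2,3,4,6-tetrahydro-5H-pyrano[3,2-c]quinolin-5-one (C2 epimers), via ynone 14 (not isolated), via hemiketal 15 (not isolated)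
Conditions: MnO2 (20 equiv), CH2Cl2, rt; filter, concentrate; then MeOH, camphorsulfonic acid (10 mol %), 3 Å sieves, rt
Reagents that add atoms: methanol, CO
Why: MnO2 oxidation of the propargylic alcohol gives an ynone that closes onto the quinolone hydroxyl as the cyclic hemiketal (the behaviour of warfarin-type adducts), and acid-catalysed exchange with methanol locks pyran B as a mixed ketal with an exocyclic leaving group.

Step 7
Reactants: 16 the alkynyl methyl ketal
Product: 17 (2S,4R)-7,8-dimethoxy-2,6-dimethyl-4-(2-methylprop-1-en-1-yl)-2-[(trimethylsilyl)ethynyl]-2,3,4,6-tetrahydro-5H-pyrano[3,2-c]quinolin-5-one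
Conditions: AlMe3 (4 equiv), CH2Cl2, −78 → 0 °C; then aq. potassium sodium tartrate
Reagents that add atoms: trimethylaluminium, C[Al](C)C
Why: Organoaluminium substitution of a ketal through the alkynyl-stabilised cyclic oxocarbenium ion (C-glycoside-type methylation); methyl should add to the flattened ring on the face opposite the C4 isobutenyl group, so the alkynyl group ends up cis to it (Cc = S), as the later bridging requires.

Step 8
Reactants: 17 the silyl alkyne
Product: 18 (2S,4R)-2-ethynyl-7,8-dimethoxy-2,6-dimethyl-4-(2-methylprop-1-en-1-yl)-2,3,4,6-tetrahydro-5H-pyrano[3,2-c]quinolin-5-one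
Conditions: K2CO3 (0.2 equiv), MeOH, rt
Reagents that add atoms: none
Why: Base-catalysed methanolysis of the C(sp)–Si bond is routine and touches neither the tertiary ether nor the alkene.

Step 9
Reactants: 6 4-hydroxy-7,8-dimethoxy-1-methylquinolin-2(1H)-one
Product: 19 4-hydroxy-3-iodo-7,8-dimethoxy-1-methylquinolin-2(1H)-one
Conditions: N-iodosuccinimide (1.05 equiv), MeCN, 0 °C → rt
Reagents that add atoms: N-iodosuccinimide, O=C1CCC(=O)N1I
Why: Electrophilic iodination occurs at C3, the enol carbon and by far the most nucleophilic position, as is known for 4-hydroxy-2-quinolones.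

Step 10
Reactants: 19 the 3-iodoquinolone
Product: 20 3-iodo-7,8-dimethoxy-1-methyl-2-oxo-1,2-dihydroquinolin-4-yl 2,2-dimethylpropanoate
Conditions: pivaloyl chloride, Et3N, 4-(dimethylamino)pyridine (5 mol %), CH2Cl2, 0 °C
Reagents that add atoms: pivaloyl chloride, CC(C)(C)C(Cl)=O
Why: O-acylation of the acidic enol masks the hydroxyl that would otherwise close a furan onto the alkyne under Pd/Cu catalysis, and the ester can later be removed without acid.

Step 11
Reactants: 18 the terminal alkyne; 20 the iodoquinolone pivalate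
Product: 21 3-{[(2S,4R)-7,8-dimethoxy-2,6-dimethyl-4-(2-methylprop-1-en-1-yl)-5-oxo-3,4,5,6-tetrahydro-2H-pyrano[3,2-c]quinolin-2-yl]ethynyl}-7,8-dimethoxy-1-methyl-2-oxo-1,2-dihydroquinolin-4-yl 2,2-dimethylpropanoate
Conditions: Pd(PPh3)2Cl2 (5 mol %), CuI (10 mol %), Et3N, THF, 40 °C
Reagents that add atoms: none
Why: Sonogashira coupling of a 3-iodo-4-acyloxy-2-quinolone with a terminal alkyne forms C3(A)–Ca; Et3N is non-nucleophilic and should leave the pivalate intact.

Step 12
Reactants: 21 the coupled pivalate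
Product: 22 3-{[(2S,4R)-7,8-dimethoxy-2,6-dimethyl-4-(2-methylprop-1-en-1-yl)-5-oxo-3,4,5,6-tetrahydro-2H-pyrano[3,2-c]quinolin-2-yl]ethynyl}-4-hydroxy-7,8-dimethoxy-1-methylquinolin-2(1H)-one
Conditions: n-BuNH2 (2 equiv), THF, 0 °C; aq. citric acid wash; thiol-silica treatment to remove Pd and Cu; used at once
Reagents that add atoms: none
Why: Aminolysis of the activated enol ester frees the 4-hydroxyl under non-acidic conditions, sparing the tertiary propargylic ether, which would ionise easily under acid.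

Step 13
Reactants: 22 the alkynyl hydroxyquinolone
Product: 24 CNP0237003.1 (target; Cc S, Ce R, Cf S), via vinylidene quinone methide 23 (not isolated)
Conditions: 1,4-diazabicyclo[2.2.2]octane (20 mol %), CHCl3, 25 → 50 °C, metal-free
Reagents that add atoms: none
Why: Proposed new method: the amine should shuttle the acidic 4-OH proton of 22 to the distal alkyne carbon Cb, giving the allenic quinone methide 23, whose O=C4–C3=Ca oxadiene adds to the tethered Cf=CMe2 alkene in an asynchronous inverse-demand oxa-[4+2] (Ca–Cf leading, O–CMe2 following at the cation-stabilising terminus) with re-aromatisation of quinolone A. The closest known reaction type is the base- or hydrogen-bond-catalysed generation of vinylidene o-quinone methides from 2-alkynyl phenols and naphthols with intramolecular [4+2] capture, extended here to a 3-alkynyl-4-hydroxy-2-quinolone carrying an alkyl-substituted alkyne. The cyclohexene closes by 6-exo attack of Cf on the allene carbon Ca across the three-atom tether Cc–Cd–Ce (Ca=Cb stays endocyclic), and pyran A closes as the six-membered hetero-ring of the cycloaddition through the O–CMe2 bond. The new centre Cf is controlled by allylic 1,3-strain: Ce–H eclipses the trisubstituted alkene, and the cis-diaxial tether brings Ca onto the alkene face on the side of Cd, which places CMe2 anti to quinolone B. The step needs the C4 ketone oxygen rather than the C2 amide oxygen as the diene terminus, which the more electrophilic enone-type oxadiene and the retained 2-quinolone amide should secure. It also needs [4+2] to outrun 5-endo closure of the hydroxyl onto the alkyne, for which the weak amine base and the removal of Pd and Cu are provided.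

**Compound list**

1 | 2,3-dimethoxyaniline | COc1cccc(N)c1OC | starting material
2 | 2,3-dimethoxy-N-(methoxymethyl)aniline | COCNc1cccc(OC)c1OC | intermediate
3 | 2,3-dimethoxy-N-methylaniline | CNc1cccc(OC)c1OC | intermediate
4 | diethyl malonate | CCOC(=O)CC(=O)OCC | starting material
5 | ethyl 3-[(2,3-dimethoxyphenyl)(methyl)amino]-3-oxopropanoate | CCOC(=O)CC(=O)N(C)c1cccc(OC)c1OC | intermediate
6 | 4-hydroxy-7,8-dimethoxy-1-methylquinolin-2(1H)-one | Cn1c(=O)cc(O)c2ccc(OC)c(OC)c21 | intermediate
7 | 3-methylbut-2-enal | CC(C)=CC=O | starting material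
8 | (triphenylphosphoranylidene)acetaldehyde | O=CC=P(c1ccccc1)(c1ccccc1)c1ccccc1 | starting material
9 | (2E)-5-methylhexa-2,4-dienal | CC(C)=C/C=C/C=O | intermediate
10 | (3R)-3-(4-hydroxy-7,8-dimethoxy-1-methyl-2-oxo-1,2-dihydroquinolin-3-yl)-5-methylhex-4-enal | O=CC[C@H](C=C(C)C)c1c(O)c2ccc(OC)c(OC)c2n(C)c1=O | intermediate
11 | (4R)-2-hydroxy-7,8-dimethoxy-6-methyl-4-(2-methylprop-1-en-1-yl)-2,3,4,6-tetrahydro-5H-pyrano[3,2-c]quinolin-5-one | OC1C[C@H](C=C(C)C)c2c(O1)c1ccc(OC)c(OC)c1n(C)c2=O | intermediate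
12 | ethynyltrimethylsilane | C[Si](C)(C)C#C | starting material
13 | 4-hydroxy-3-[(4R,6RS)-6-hydroxy-2-methyl-8-(trimethylsilyl)oct-2-en-7-yn-4-yl]-7,8-dimethoxy-1-methylquinolin-2(1H)-one | CC(C)=C[C@@H](CC(O)C#C[Si](C)(C)C)c1c(O)c2ccc(OC)c(OC)c2n(C)c1=O | intermediate
14 | 4-hydroxy-7,8-dimethoxy-1-methyl-3-[(4R)-2-methyl-6-oxo-8-(trimethylsilyl)oct-2-en-7-yn-4-yl]quinolin-2(1H)-one | CC(C)=C[C@@H](CC(=O)C#C[Si](C)(C)C)c1c(O)c2ccc(OC)c(OC)c2n(C)c1=O | intermediate
15 | (4R)-2-hydroxy-7,8-dimethoxy-6-methyl-4-(2-methylprop-1-en-1-yl)-2-[(trimethylsilyl)ethynyl]-2,3,4,6-tetrahydro-5H-pyrano[3,2-c]quinolin-5-one | C[Si](C)(C)C#CC1(O)C[C@H](C=C(C)C)c2c(O1)c1ccc(OC)c(OC)c1n(C)c2=O | intermediate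
16 | (4R)-2,7,8-trimethoxy-6-methyl-4-(2-methylprop-1-en-1-yl)-2-[(trimethylsilyl)ethynyl]-2,3,4,6-tetrahydro-5H-pyrano[3,2-c]quinolin-5-one | C[Si](C)(C)C#CC1(OC)C[C@H](C=C(C)C)c2c(O1)c1ccc(OC)c(OC)c1n(C)c2=O | intermediate
17 | (2S,4R)-7,8-dimethoxy-2,6-dimethyl-4-(2-methylprop-1-en-1-yl)-2-[(trimethylsilyl)ethynyl]-2,3,4,6-tetrahydro-5H-pyrano[3,2-c]quinolin-5-one | C[Si](C)(C)C#C[C@]1(C)C[C@H](C=C(C)C)c2c(O1)c1ccc(OC)c(OC)c1n(C)c2=O | intermediate
18 | (2S,4R)-2-ethynyl-7,8-dimethoxy-2,6-dimethyl-4-(2-methylprop-1-en-1-yl)-2,3,4,6-tetrahydro-5H-pyrano[3,2-c]quinolin-5-one | C#C[C@]1(C)C[C@H](C=C(C)C)c2c(O1)c1ccc(OC)c(OC)c1n(C)c2=O | intermediate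
19 | 4-hydroxy-3-iodo-7,8-dimethoxy-1-methylquinolin-2(1H)-one | Cn1c(=O)c(I)c(O)c2ccc(OC)c(OC)c21 | intermediate
20 | 3-iodo-7,8-dimethoxy-1-methyl-2-oxo-1,2-dihydroquinolin-4-yl 2,2-dimethylpropanoate | Cn1c(=O)c(I)c(OC(=O)C(C)(C)C)c2ccc(OC)c(OC)c21 | intermediate
21 | pivalate of 22 at the 4-oxygen of quinolone A | Cn1c(=O)c(C#C[C@]3(C)C[C@H](C=C(C)C)c4c(O3)c3ccc(OC)c(OC)c3n(C)c4=O)c(OC(=O)C(C)(C)C)c2ccc(OC)c(OC)c21 | intermediate
22 | 3-{[(2S,4R)-7,8-dimethoxy-2,6-dimethyl-4-(2-methylprop-1-en-1-yl)-5-oxo-3,4,5,6-tetrahydro-2H-pyrano[3,2-c]quinolin-2-yl]ethynyl}-4-hydroxy-7,8-dimethoxy-1-methylquinolin-2(1H)-one | Cn1c(=O)c(C#C[C@]3(C)C[C@H](C=C(C)C)c4c(O3)c3ccc(OC)c(OC)c3n(C)c4=O)c(O)c2ccc(OC)c(OC)c21 | intermediate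
23 | 3-{2-[(2S,4R)-7,8-dimethoxy-2,6-dimethyl-4-(2-methylprop-1-en-1-yl)-5-oxo-3,4,5,6-tetrahydro-2H-pyrano[3,2-c]quinolin-2-yl]ethenylidene}-7,8-dimethoxy-1-methylquinoline-2,4(1H,3H)-dione | CN1C(=O)C(=C=C[C@]3(C)C[C@H](C=C(C)C)c4c(O3)c3ccc(OC)c(OC)c3n(C)c4=O)C(=O)c2ccc(OC)c(OC)c21 | intermediate
24 | CNP0237003.1 (Cc S, Ce R, Cf S) | COc1ccc2c3c(c(=O)n(C)c2c1OC)C1=C[C@]2(C)C[C@@H](c4c(c5ccc(OC)c(OC)c5n(C)c4=O)O2)[C@@H]1C(C)(C)O3 | target

**Step count**

Total: 13 steps. Longest linear sequence: 10 steps (1, 2, 4, 5, 6, 7, 8, 11, 12, 13).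

**Steps most likely to fail**

Step 13. The proton transfer to Cb may stall, the quinolonate oxygen may close 5-endo onto the alkyne, or the amide oxygen may take part as diene terminus. The fallback is a domino Knoevenagel/hetero-Diels–Alder sequence at the aldehyde oxidation level, setting out from 18 and 6 and coming back at 24. Hydroboration of 18 with dicyclohexylborane (the terminal alkyne reacts before the trisubstituted alkene) and NaBO3 oxidation would give the pyranylacetaldehyde F1. Amine-catalysed α-selenenylation with N-(phenylselanyl)phthalimide would give the α-phenylselanyl aldehyde F2. Condensation of F2 with 6 (ethylenediammonium diacetate, MeCN, 60 °C) would give the 3-alkylidene-quinoline-2,4-dione F3, not isolated, whose oxadiene adds to the isobutenyl group to form the selenide cycloadduct F4 (Ca–Cb saturated, SePh on Cb). Oxidation with H2O2 and syn-elimination of the selenoxide, which can only take the hydrogen on Ca because Cc is quaternary, would install Ca=Cb and give 24.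

Step 7. Ionisation may occur by loss of the ring (quinolonate) oxygen instead of methoxide, leading to acyclic methylation, or methyl may add at the alkyne terminus. The fallback forms the O–Cc bond last: it sets out from 15 (step 6 stopped after the oxidation) and comes back at 17. MeMgBr with CeCl3 would add to the open ynone form to give the tertiary propargylic alcohol F5 as both carbinol epimers. Bi(OTf)3 (5 mol %, CH2Cl2, 0 °C) would then close pyran B through the propargylic cation to give 17 together with its C2 epimer F6. The two are separated by chromatography and F6 is re-equilibrated under the same acid.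

Step 4. Competing 1,6-addition to the dienal, low facial selectivity, or erosion by retro-Michael reaction may occur. The fallback is an oxidative N-heterocyclic-carbene annulation, setting out from 6 and 9 and coming back at 11. A chiral aminoindanol-derived N-mesityl triazolium salt, 1,8-diazabicyclo[5.4.0]undec-7-ene and 3,3',5,5'-tetra-tert-butyldiphenoquinone would give, through the α,β-unsaturated acyl azolium, the dihydropyranone F7. Reduction with i-Bu2AlH (CH2Cl2, −78 °C) would then give lactol 11.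

**Further compounds**

F1 | step 13 | 2-[(2S,4R)-7,8-dimethoxy-2,6-dimethyl-4-(2-methylprop-1-en-1-yl)-5-oxo-3,4,5,6-tetrahydro-2H-pyrano[3,2-c]quinolin-2-yl]acetaldehyde | O=CC[C@]1(C)C[C@H](C=C(C)C)c2c(O1)c1ccc(OC)c(OC)c1n(C)c2=O
F2 | step 13 | 2-(phenylselanyl) derivative of F1 (epimers at the selenium-bearing carbon) | O=CC([Se]c1ccccc1)[C@]2(C)C[C@H](C=C(C)C)c3c(O2)c2ccc(OC)c(OC)c2n(C)c3=O
F3 | step 13 | 3-alkylidene-7,8-dimethoxy-1-methylquinoline-2,4(1H,3H)-dione from F2 and 6 | CN1C(=O)C(=CC([Se]c2ccccc2)[C@]3(C)C[C@H](C=C(C)C)c4c(O3)c3ccc(OC)c(OC)c3n(C)c4=O)C(=O)c2ccc(OC)c(OC)c21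
F4 | step 13 | Ca,Cb-dihydro target carrying phenylselanyl on Cb | COc1ccc2c3c(c(=O)n(C)c2c1OC)C1C([Se]c6ccccc6)[C@]2(C)C[C@@H](c4c(c5ccc(OC)c(OC)c5n(C)c4=O)O2)[C@@H]1C(C)(C)O3
F5 | step 7 | 4-hydroxy-3-[(4R,6RS)-6-hydroxy-2,6-dimethyl-8-(trimethylsilyl)oct-2-en-7-yn-4-yl]-7,8-dimethoxy-1-methylquinolin-2(1H)-one | CC(C)=C[C@@H](CC(C)(O)C#C[Si](C)(C)C)c1c(O)c2ccc(OC)c(OC)c2n(C)c1=O
F6 | step 7 | (2R,4R)-epimer of 17 | C[Si](C)(C)C#C[C@@]1(C)C[C@H](C=C(C)C)c2c(O1)c1ccc(OC)c(OC)c1n(C)c2=O
F7 | step 4 | (4R)-7,8-dimethoxy-6-methyl-4-(2-methylprop-1-en-1-yl)-3,4-dihydro-2H-pyrano[3,2-c]quinoline-2,5(6H)-dione | O=C1C[C@H](C=C(C)C)c2c(O1)c1ccc(OC)c(OC)c1n(C)c2=O
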